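**Retrosynthetic overview**
1. Target ⇐ hydroxyl-directed nucleophilic epoxidation of the (1E,4Z)-dienone 22, which already carries the cis-lactone, the tiglate and the free C10–OH.
2. 22 ⇐ ring expansion 5+7 → 10: β-scission of the C3–C9 bond of the C3 alkoxy radical of hydroazulenol 20, then E1cB opening of a C1/C10 methylene acetal.
3. 20 ⇐ RCM (C4=C5) ⇐ isopropenyl addition to cyclopentanone 17 ⇐ acetalisation/oxa-Michael on cyclopentenone 16.
4. 16 ⇐ syn-allylboration/lactonisation of acrolein (C6–C7) with allylboronate 13 ⇐ tigloylation ⇐ anti boron aldol (C8–C9) of enone 9 with enal 5.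
5. Ring order: cyclopentane (from 6) → γ-lactone → dioxolane (temporary) → cycloheptene → cyclodecadienone → oxirane.

Assumption: labels C1–C15 are germacrane positions of the target (C1–C2 epoxide, C3 ketone, C4=C5, C6–O lactone, C8–O ester, C10 carbinol, C11=C13 methylene); I read the SMILES as (1R,2R,6S,7R,8R,10R), 4Z, cis-fused lactone, (E)-2-methylbut-2-enoate.

**Step 1**
Reactants: 1 methyl acrylate; 2 2,2-dimethoxyacetaldehyde
Product: 3 methyl 3-hydroxy-4,4-dimethoxy-2-methylidenebutanoate (racemic)
Conditions: DABCO (0.3 equiv), 1,4-dioxane/H2O 1:1, rt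
Reagents that add atoms: none
Why: Morita–Baylis–Hillman reaction of an activated α-alkoxy aldehyde; the carbinol stereocentre is erased in step 2.

**Step 2**
Reactants: 3 methyl 3-hydroxy-4,4-dimethoxy-2-methylidenebutanoate
Product: 5 methyl (2E)-4-oxo-2-[(pinacolatoboryl)methyl]but-2-enoate, via allylboronate acetal 4 (not isolated)
Conditions: B2pin2 (1.2 equiv), Pd(MeCN)4(BF4)2 (5 mol%), DMSO/MeOH, 50 °C; then 1 M aq HCl, acetone, 0 °C
Reagents that add atoms: bis(pinacolato)diboron CC1(C)OB(OC1(C)C)B1OC(C)(C)C(C)(C)O1; water O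
Why: Pd-catalysed allylic C–O borylation with allylic transposition (η3-allyl-Pd borylated at the CH2 terminus) gives the thermodynamic E-enoate with the C8 carbon cis to CH2Bpin, and acetal hydrolysis then frees the aldehyde.

**Step 3**
Reactants: 6 3-methylcyclopent-2-en-1-one
Product: 8 (3S)-3-hydroxy-3-methylcyclopentan-1-one, via boryl ketone 7 (not isolated)
Conditions: B2pin2 (1.1 equiv), CuPF6(MeCN)4 (5 mol%), QuinoxP* (6 mol%, enantiomer giving 3S), LiOt-Bu (10 mol%), MeOH (2 equiv), DMSO, rt; then NaBO3·4H2O, THF/H2O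
Reagents that add atoms: bis(pinacolato)diboron CC1(C)OB(OC1(C)C)B1OC(C)(C)C(C)(C)O1 (Bpin of 7); sodium perborate [Na+].[Na+].O[B-]1(O)OO[B-](O)(O)OO1 (hydroxyl O of 8)
Why: Cu(I)-catalysed enantioselective conjugate boration of a β-substituted cyclic enone, in which the chiral bisphosphine–Cu–Bpin complex selects the enone face, followed by stereoretentive C–B oxidation, sets the C10 tertiary carbinol.

**Step 4**
Reactants: 8 (3S)-3-hydroxy-3-methylcyclopentan-1-one
Product: 9 (4R)-4-hydroxy-4-methylcyclopent-2-en-1-one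
Conditions: IBX (2 equiv), 4-methoxypyridine N-oxide (2 equiv), DMSO, 30 °C
Reagents that add atoms: none
Why: IBX ketone α,β-dehydrogenation, which can only desaturate C1–C2 because C10 is quaternary; C10 is untouched (S→R is a CIP priority change only).

**Step 5**
Reactants: 9 (4R)-4-hydroxy-4-methylcyclopent-2-en-1-one; 5 methyl (2E)-4-oxo-2-[(pinacolatoboryl)methyl]but-2-enoate
Product: 11 methyl (2E)-4-hydroxy-4-[2-hydroxy-2-methyl-5-oxocyclopent-3-en-1-yl]-2-[(pinacolatoboryl)methyl]but-2-enoate (anti-aldol; C9 chain trans to the ring OH; C8–O and C10–O 1,3-anti), via boron dienolate 10 (not isolated)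
Conditions: c-Hex2BCl (2.2 equiv), i-Pr2NEt (2.5 equiv), Et2O, −78 → 0 °C; 5, −78 °C; MeOH/pH 7 buffer, diethanolamine work-up (no peroxide)
Reagents that add atoms: chlorodicyclohexylborane ClB(C1CCCCC1)C1CCCCC1 (boryl groups of 10 only; nothing remains in 11)
Why: Boron-mediated anti-aldol through a Zimmerman–Traxler chair of the E-configured cyclic α′-enolate, the aldehyde adding to C9 anti to the bulky C10–OBCy2 (cis to CH3), so that C10 is relayed through C9 to C8; the pinacol boronate is a spectator.

**Step 6**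
Reactants: 11 aldol adduct; 12 (2E)-2-methylbut-2-enoyl chloride (tigloyl chloride)
Product: 13 8-O-tiglate of 11
Conditions: pyridine, DMAP (5 mol%), CH2Cl2, 0 °C
Reagents that add atoms: none
Why: Acylation of the secondary C8–OH with retention, the tertiary C10–OH being unreactive; the non-chelating ester also blocks C8–O from lactonising in step 7.

**Step 7**
Reactants: 13 8-O-tiglate allylboronate; 14 acrolein
Product: 16 cis-α-methylidene-γ-butyrolactone (C6 vinyl and C7 chain cis; C7/C8 anti) bearing the 8-O-tiglate and the hydroxy cyclopentenone, via borate adduct 15 (not isolated)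
Conditions: 14 (3 equiv), Sc(OTf)3 (10 mol%), toluene, −40 → 0 °C; then p-TsOH·H2O (10 mol%), rt
Reagents that add atoms: none
Why: Lewis-acid-accelerated allylboration with tandem lactonisation through a closed chair in which the C8 group, cis to CH2B, sits axial (6,7-syn, hence cis-lactone), while C8 sets the face (C8–H eclipses the alkene by A1,3 strain and the aldehyde adds anti to the bulky cyclopentenyl C9).

**Step 8**
Reactants: 16 lactone cyclopentenone
Product: 17 cis-fused methylene acetal (1,3-dioxolane across C1–O and C10–O) cyclopentanone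
Conditions: (CH2O)n (5 equiv), (PhO)2PO2H (10 mol%), 4 Å MS, CH2Cl2, 35 °C
Reagents that add atoms: formaldehyde (from paraformaldehyde) C=O
Why: Brønsted-acid acetalisation/oxa-Michael cascade in which the formaldehyde hemiacetal of the C10–OH adds 5-exo to C1 of the enone, necessarily cis to C10–O; this protects C10–O, saturates C2 and installs a C1–O leaving group.

**Step 9**
Reactants: 17 acetal cyclopentanone; 18 isopropenylmagnesium bromide
Product: 19 C3 tertiary alcohol (isopropenyl trans to the C9 chain)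
Conditions: CeCl3 (3 equiv), 18 (2.5 equiv), THF, −78 °C
Reagents that add atoms: none
Why: Organocerium 1,2-addition, chemoselective for the ketone over lactone and ester, from the face anti to the C9 chain; the C3 configuration is erased in step 11.

**Step 10**
Reactants: 19 diene alcohol
Product: 20 trans-fused hydroazulenol (cyclopentane/cycloheptene with lactone and dioxolane)
Conditions: Hoveyda–Grubbs II (10 mol%), toluene (2 mM), 80 °C
Reagents that add atoms: none
Why: Ring-closing metathesis of the isopropenyl and C6-vinyl groups closes the seven-membered ring and enforces the 4Z alkene; the electron-poor methylidene lactone and tiglate do not take part.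

**Step 11**
Reactants: 20 hydroazulenol
Product: 22 (6S,7R,8R,10R)-10-hydroxy-3-oxo-8-tigloyloxygermacra-1E,4Z,11(13)-trien-6,12-olide, via ring-opened ketone 21 (not isolated)
Conditions: [Ir(dF(CF3)ppy)2(5,5′-d(CF3)bpy)]PF6 (2 mol%), Bu4P+ (MeO)2PO2− (25 mol%), 2,4,6-(i-Pr)3C6H2SH (30 mol%), PhCF3, blue LEDs, 25 °C; then DBU (2 equiv), 0 °C
Reagents that add atoms: none
Why: Proposed new method: photocatalytic proton-coupled electron transfer homolyses the O–H of the tertiary allylic C3–OH, and the alkoxy radical fragments to the secondary C9 radical (C3–C4 is vinylic; C3–C2 would give a primary radical and can re-close), opening the fused 5/7 system to the ten-membered Z-enone, with thiol hydrogen-atom transfer capping C9 as a non-stereogenic CH2; DBU then expels the C1 acetal oxygen by E1cB (loss of CH2O) to give the 1E-enone and free C10–OH; the closest known reactions are PCET ring-opening and ring-expansion of simple cycloalkanols and hypoiodite or Pb(OAc)4 β-fragmentation of bicyclic carbinols to medium-ring ketones, neither shown for a fused allylic carbinol giving a cyclodecadienone.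

**Step 12**
Reactants: 22 dienone
Product: 23 target (1R,2R,6S,7R,8R,10R)-1,2-epoxy-10-hydroxy-3-oxo-8-tigloyloxygermacra-4Z,11(13)-dien-6,12-olide
Conditions: t-BuOOH (2 equiv, in decane), DBU (1.2 equiv), CH2Cl2, 0 °C
Reagents that add atoms: tert-butyl hydroperoxide CC(C)(C)OO
Why: Weitz–Scheffer nucleophilic epoxidation in which the C10–OH hydrogen-bonds the peroxide anion and delivers it to C1 on its own side of the disubstituted E-enone (expected to be faster than the α-methyl enone or the acrylate-type lactone); ring closure gives the trans (1R,2R)-epoxide syn to the hydroxyl.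

**Compound list**
1 | methyl acrylate | C=CC(=O)OC | starting material
2 | 2,2-dimethoxyacetaldehyde | COC(OC)C=O | starting material
3 | methyl 3-hydroxy-4,4-dimethoxy-2-methylidenebutanoate (racemic) | C=C(C(=O)OC)C(O)C(OC)OC | intermediate
4 | methyl (2E)-4,4-dimethoxy-2-[(4,4,5,5-tetramethyl-1,3,2-dioxaborolan-2-yl)methyl]but-2-enoate | COC(OC)/C=C(/C(=O)OC)CB1OC(C)(C)C(C)(C)O1 | intermediate (not isolated)
5 | methyl (2E)-4-oxo-2-[(4,4,5,5-tetramethyl-1,3,2-dioxaborolan-2-yl)methyl]but-2-enoate | O=C/C=C(/C(=O)OC)CB1OC(C)(C)C(C)(C)O1 | intermediate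
6 | 3-methylcyclopent-2-en-1-one | CC1=CC(=O)CC1 | starting material
7 | (3R)-3-methyl-3-(4,4,5,5-tetramethyl-1,3,2-dioxaborolan-2-yl)cyclopentan-1-one | O=C1CC[C@](C)(B2OC(C)(C)C(C)(C)O2)C1 | intermediate (not isolated)
8 | (3S)-3-hydroxy-3-methylcyclopentan-1-one | O=C1CC[C@](C)(O)C1 | intermediate
9 | (4R)-4-hydroxy-4-methylcyclopent-2-en-1-one | O=C1C=C[C@](C)(O)C1 | intermediate
10 | O,O′-bis(dicyclohexylboryl) dienolate of 9 (enolate C3=C9; borinate on C10–O) | C[C@]1(OB(C2CCCCC2)C2CCCCC2)C=CC(OB(C2CCCCC2)C2CCCCC2)=C1 | intermediate (not isolated)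
11 | anti-aldol adduct: methyl (2E)-4-hydroxy-4-[2-hydroxy-2-methyl-5-oxocyclopent-3-en-1-yl]-2-[(pinacolatoboryl)methyl]but-2-enoate; C9 chain trans to ring OH | O=C1C=C[C@](C)(O)[C@H]1[C@@H](O)/C=C(/C(=O)OC)CB2OC(C)(C)C(C)(C)O2 | intermediate
12 | (2E)-2-methylbut-2-enoyl chloride (tigloyl chloride) | C/C=C(\C)C(=O)Cl | starting material
13 | 8-O-tiglate of 11 | O=C1C=C[C@](C)(O)[C@H]1[C@@H](OC(=O)/C(C)=C/C)/C=C(/C(=O)OC)CB2OC(C)(C)C(C)(C)O2 | intermediate
14 | acrolein | C=CC=O | starting material
15 | allylboration adduct: methyl 2-methylidene ester with C6–O–Bpin (6,7-syn; 7,8-anti) | C=C(C(=O)OC)[C@@H]([C@@H](OB1OC(C)(C)C(C)(C)O1)C=C)[C@H](OC(=O)/C(C)=C/C)[C@H]2C(=O)C=C[C@]2(C)O | intermediate (not isolated)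
16 | cis-fused α-methylidene-γ-butyrolactone (C6 vinyl) with 8-O-tiglate and 4-hydroxy-4-methylcyclopentenone | C=C1C(=O)O[C@@H](C=C)[C@H]1[C@H](OC(=O)/C(C)=C/C)[C@H]2C(=O)C=C[C@]2(C)O | intermediate
17 | C1/C10 methylene acetal (cis-fused 1,3-dioxolane) cyclopentanone | C=C1C(=O)O[C@@H](C=C)[C@H]1[C@H](OC(=O)/C(C)=C/C)[C@H]2C(=O)C[C@@H]3OCO[C@]23C | intermediate
18 | isopropenylmagnesium bromide | C=C(C)[Mg]Br | starting material
19 | C3 tertiary alcohol (isopropenyl trans to C9 chain) | C=C1C(=O)O[C@@H](C=C)[C@H]1[C@H](OC(=O)/C(C)=C/C)[C@H]2[C@](O)(C(C)=C)C[C@@H]3OCO[C@]23C | intermediate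
20 | trans-fused hydroazulenol (C3–OH; C4=C5 in the seven-membered ring; lactone; dioxolane) | C=C1C(=O)O[C@H]2/C=C(/C)[C@]3(O)C[C@@H]4OCO[C@]4(C)[C@H]3[C@@H](OC(=O)/C(C)=C/C)[C@@H]12 | intermediate
21 | ten-membered 4Z-enone with C1/C10 methylene acetal | C=C1C(=O)O[C@H]2/C=C(/C)C(=O)C[C@@H]3OCO[C@]3(C)C[C@@H](OC(=O)/C(C)=C/C)[C@@H]12 | intermediate (not isolated)
22 | (6S,7R,8R,10R)-10-hydroxy-3-oxo-8-tigloyloxygermacra-1E,4Z,11(13)-trien-6,12-olide | C=C1C(=O)O[C@H]2/C=C(/C)C(=O)/C=C/[C@](C)(O)C[C@@H](OC(=O)/C(C)=C/C)[C@@H]12 | intermediate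
23 | CNP0383091.1: (1R,2R,6S,7R,8R,10R)-1,2-epoxy-10-hydroxy-3-oxo-8-tigloyloxygermacra-4Z,11(13)-dien-6,12-olide | C=C1C(=O)O[C@H]2/C=C(/C)C(=O)[C@@H]3O[C@H]3[C@](C)(O)C[C@@H](OC(=O)/C(C)=C/C)[C@@H]12 | target

**Totals**
Total steps: 12. Longest linear sequence: 10 (steps 3–12 from 6; the branch 1 → 5 joins at step 5 and is equally long).

**Three steps most likely to fail**

Step 11 (proposed new step). Risks: transannular 5-exo attack of the C9 radical on the new enone, competing C3–C2 scission, and thiol addition to the Michael acceptors. Fallback with known chemistry: set out from 20 and use classical hypoiodite β-fragmentation (PhI(OAc)2, I2, cyclohexane/CH2Cl2, hν, rt), which cleaves the same C3–C9 bond and traps C9 by fast iodine-atom transfer to give the 9-iodo ketone F1. Radical deiodination with (Me3Si)3SiH and Et3B/air in toluene at −20 °C then gives 21, where the route is rejoined (DBU to 22).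

Step 7. Risks: the 7,8 facial selectivity rests on substrate control, and acrolein may polymerise under Lewis acid. Fallback: set out from 4 (isolated before the acid treatment of step 2) and fix C6/C7 by catalyst control before fragment union. A chiral phosphoric acid (TRIP-type) catalysed allylboration of 14 with acid lactonisation gives the cis-lactone acetal F2. Aqueous TFA hydrolysis gives the lactone aldehyde F3. Boron aldol with dienolate 10 as in step 5 gives the C8 carbinol F4 (enolate-face control), and acylation with 12 as in step 6 rejoins the route at 16.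

Step 12. Risks: three electron-poor alkenes compete (the methylidene lactone above all), and the epoxide face must be set by the C10–OH. Fallback: set out from 22 and mask the lactone first with Me2NH (THF, 0 °C) as the amine adduct F5. Epoxidise the now most reactive 1E-enone (t-BuOOH, DBU) to the epoxy amine F6. Then MeI followed by NaHCO3 regenerates the methylidene by quaternisation/elimination, rejoining at 23.

**Further compounds**
F1 | step 11 | 9-iodo derivative of 21 (C9 epimers) | C=C1C(=O)O[C@H]2/C=C(/C)C(=O)C[C@@H]3OCO[C@]3(C)C(I)[C@@H](OC(=O)/C(C)=C/C)[C@@H]12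
F2 | step 7 | cis-4-(dimethoxymethyl)-3-methylidene-5-vinyloxolan-2-one (C6, C7 as in 16) | C=C1C(=O)O[C@@H](C=C)[C@H]1C(OC)OC
F3 | step 7 | cis-4-methylidene-5-oxo-2-vinyloxolane-3-carbaldehyde (C6, C7 as in 16) | C=C1C(=O)O[C@@H](C=C)[C@H]1C=O
F4 | step 7 | C8 carbinol corresponding to 16 without the tigloyl group | C=C1C(=O)O[C@@H](C=C)[C@H]1[C@H](O)[C@H]2C(=O)C=C[C@]2(C)O
F5 | step 12 | 13-(dimethylamino)-11,13-dihydro adduct of 22 (C11 unassigned) | CN(C)CC1C(=O)O[C@H]2/C=C(/C)C(=O)/C=C/[C@](C)(O)C[C@@H](OC(=O)/C(C)=C/C)[C@@H]12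
F6 | step 12 | 13-(dimethylamino)-11,13-dihydro adduct of 23 (C11 unassigned) | CN(C)CC1C(=O)O[C@H]2/C=C(/C)C(=O)[C@@H]3O[C@H]3[C@](C)(O)C[C@@H](OC(=O)/C(C)=C/C)[C@@H]12
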